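## The problem

The target is a 2H-chromene. Ring B (O1, C2, C3, C4, C4a, C8a) is fused to the hydroquinone-derived ring A, which carries the free C6 hydroxyl and the C8 methyl group. Ring B holds the styrenic C3=C4 alkene and the fully substituted stereocentre C2 (S), bonded to O1, a methyl group, C3 and the side chain. The chain has thirteen carbons: an E-trisubstituted C3'=C4' alkene, an E-disubstituted C6'=C7' alkene skipped from it by the C5' methylene, the tertiary allylic carbinol C8' (S) and a prenyl terminus. C2 and C8' are nine bonds apart on a flexible chain, so neither can direct the other; each must be set by a reagent, best in separate fragments. Nothing in the finished molecule tolerates rough treatment: the electron-rich chromenol oxidises in air and degrades in acid, the tertiary allylic alcohol ionises in acid, the skipped diene moves into conjugation under base or metal hydrides, and four alkenes forbid hydrogenolysis. The hardest point is C2, a quaternary, stereogenic carbon of a tertiary alkyl aryl ether, for which asymmetric C–O bond formation is not dependable. The feature that opens the problem is that C2 lies between O1 and C3. If C4 is taken out, ring B contracts to a benzofuran-3(2H)-one in which C2 is the only α-carbon of the C3 ketone, an enolisable carbon that can be allylated by asymmetric catalysis. Re-inserting one carbon between C3 and C4a rebuilds ring B, and the C3 carbonyl that remains is the handle for the C3=C4 alkene.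

## Retrosynthesis

**31 to 30.** The last bond cut is O–Si at C6, leading from 31 to its triisopropylsilyl ether 30. The forward step must be a buffered fluoride desilylation, the only deprotection that the chromenol, the tertiary allylic alcohol and the skipped diene all tolerate. A methyl ether, as found in the commercial arene, could not be removed at this stage.

**30 to 24 and 29.** The C5'–C6' bond between the allylic methylene and the vinyl carbon is cut, giving allylic bromide 24 and vinylstannane 29. Cutting C3'=C4' instead would demand an E-selective trisubstituted olefination of a ketone, and cutting C7'–C8' by a vinyl-metal addition to a methyl ketone would leave C8' uncontrolled. The chosen cut places one stereocentre in each fragment and fixes both alkene geometries before the coupling. The forward Stille coupling must join the primary allylic terminus without allylic transposition or E/Z loss and must tolerate the free tertiary hydroxyl.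

**29 to 25.** The C–Sn bond comes from hydrostannation of alkyne 28. The alkyne comes from epoxy chloride 27 by base-induced fragmentation, 27 from epoxy alcohol 26, and 26 from geraniol 25 by Sharpless asymmetric epoxidation. The C8' carbinol is thus set by a reagent on a cheap terpene, and its C–O bond is never broken afterwards.

**24 to 17.** The bromide 24 goes back through allylic alcohol 23 to enoate 22. The C3'=C4' bond of 22 is cut to aldehyde 21 and the stabilised ylide 20, which is the dependable way to an E-trisubstituted alkene. Aldehyde 21 comes from alcohol 19, and 19 from the terminal alkene of the allyl chromene 17 through borane 18. The allyl group therefore supplies C1'–C3', and the forward hydroboration must select the monosubstituted alkene over C3=C4.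

**17 to 14.** The C3=C4 alkene is traced to enol triflate 16 and then to ketone 14. Because C2 is quaternary, only C4 bears α-hydrogens, so enolate 15 and triflate 16 can form in one direction only. The forward reduction must replace C–OTf by C–H without touching the allyl group.

**14 to 11 and 12 (key disconnection).** The C3–C4 and C4–C4a bonds are cut and C4 is removed as trimethylsilyldiazomethane 12, contracting ring B to the benzofuranone 11. Cutting O1–C2 instead would require etherification at a hindered tertiary carbon without stereocontrol, and cutting C4–C4a alone leaves the same problem in a propargylic ether. The ring contraction turns C2 into an α-carbon that can be made quaternary by enolate chemistry, and 11 is a simple bicyclic ketone. The forward reaction must add the diazoalkane to a hindered aryl ketone, shift the aryl carbon and stop after one insertion. Using the silylated diazoalkane gives the C4-silylated ketone 13 first, which shields the new ketone from a second insertion.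

**11 to 7 and 8.** The C2–allyl bond is cut. Ketone 11 is traced to the allyl enol carbonate 10, and 10 to the racemic ketone 7 through enolate 9 and allyl chloroformate 8. The forward decarboxylative allylation generates the enolate only at C2 and must choose its face. The stereocentre of 7 is lost in 10, so 7 can be racemic.

**7 to 1 and 2.** The silyl ether 7 comes from phenol 6, and 6 from methyl ether 5. The C3–C3a bond of 5 is cut to acid chloride 4 and acid 3, and the O–C2 bond of 3 to 4-methoxy-2-methylphenol 1 and 2-chloropropanoic acid 2. The methoxy group and the ortho methyl group of 1 leave one position for the Friedel–Crafts closure, so the substitution pattern of ring A is fixed by the starting material.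

## Roads not taken

**Alternative 1:** Ring A itself is the retron. Three arene bonds (C4a–C8a, C5–C6, C7–C8) are cut, which unravels rings A and B together into the ynol-ether diyne A1, (3Z,5S)-5,9-dimethyl-5-(prop-1-yn-1-yloxy)deca-3,8-dien-1-yne, and ethynylboronic acid pinacol ester A2. In the forward step Cp*RuCl(cod), a divalent ruthenium complex, would join the two tethered alkynes of A1 in a ruthenacycle and insert A2 to give the boronate A3, (S)-2,8-dimethyl-2-(4-methylpent-3-en-1-yl)-6-(pinacolboryl)-2H-chromene.

- Merits: both rings form in one step, the C–B bond is a latent C6 hydroxyl that needs no protecting-group exchange, and no arene starting material is required. In step count for the core this road is clearly better than the chosen one.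
- Weak points:
  - A1 is an allyl alkynyl ether (C≡C–O–C2–C3=C4). Such ethers undergo [3,3]-sigmatropic shift to ketenes at or below room temperature, and tertiary alkyl ynol ethers also fragment on mild heating.
  - Making A1 requires alkynylating a hindered tertiary alkoxide.
  - C2 is not set by the key step and must be built beforehand in an acyclic tertiary alcohol.
  - Boron must end at C6 and not C7, which rests on a steric preference in the insertion of A2.
  - A3 holds only six chain carbons, so an SeO2 oxidation of the terminal E-methyl group would precede the same bromide and Stille steps.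
- Comparison: the chosen plan sets against the shorter core a sequence of stable, storable intermediates and a catalytic asymmetric C–C bond formation for C2.

**Alternative 2:** Only the C4–C4a bond is cut. The precursor is the aryl propargyl ether A4, ethyl (2E,6S)-2,6-dimethyl-6-[2-methyl-4-(pivaloyloxy)phenoxy]oct-2-en-7-ynoate. A cationic monovalent gold complex would activate the terminal alkyne, and the free ortho carbon of the arene would attack in a 6-endo hydroarylation to give A5, ethyl (S,E)-5-[2,8-dimethyl-6-(pivaloyloxy)-2H-chromen-2-yl]-2-methylpent-2-enoate.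

- Merits: this is the mildest and best-precedented chromene closure of the four, the ortho methyl group leaves one site of attack, and A5 corresponds to enoate 22 of the chosen route. As a ring-forming step it is safer than the ring expansion, and the route would be several steps shorter.
- Weak points: the whole difficulty moves into A4. Its quaternary stereocentre is a tertiary propargylic aryl ether. Substitution of tertiary propargylic electrophiles by phenols passes through planar cationic or allenylidene intermediates and has no general enantioselective form. O-arylation of an enantiopure tertiary propargylic alcohol with an electron-rich arene is not dependable.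
- Comparison: the chosen plan accepts a riskier ring-forming step and more operations in order to make C2 by enolate allylation, a reaction type proven for quaternary α-carbons.

**Alternative 3:** The O1–C2 and C3–C4 bonds are cut. The salicylaldehyde A6, 5-(tert-butyldimethylsilyloxy)-2-hydroxy-3-methylbenzaldehyde, and the tetraenal A7, (2E,6E,9E,11S)-11-hydroxy-3,7,11,15-tetramethylhexadeca-2,6,9,14-tetraenal, would be joined by a diarylprolinol silyl ether through iminium oxa-Michael addition and intramolecular aldol condensation. The product is A8, (S)-6-(tert-butyldimethylsilyloxy)-2-[(3E,6E,8S)-8-hydroxy-4,8,12-trimethyltrideca-3,6,11-trien-1-yl]-2,8-dimethyl-2H-chromene-3-carbaldehyde, whose formyl group would then be removed.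

- Merits: this is the most convergent road. Ring B, C2 and the complete chain arrive in one step, and in number of operations on the core it is better than the chosen plan.
- Weak points:
  - The oxa-Michael addition must create a fully substituted C–O stereocentre at a β,β-disubstituted enal. Iminium formation there is slow, the catalyst must distinguish a methyl from a methylene group at the β-carbon, the iminium and dienamine forms scramble the enal geometry, and the addition is reversible.
  - Deformylation of A8 needs a rhodium decarbonylation, for example with RhCl(PPh3)3 at high temperature, in the presence of a skipped diene and a tertiary allylic alcohol.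
  - A7 must be built in full before the uncertain step, so the costly fragment is put at risk first.
- Comparison: the chosen plan is longer but fixes C2 on a small, cheap intermediate and attaches the valuable chain fragment last.

Key step: step 7

Assumption: the (S,S) enantiomer of the ligand in step 6 is taken to give the S configuration at C2 by analogy with enol carbonates of 2-methyl-1-tetralone; if the sense is the reverse, the (R,R) ligand is used and nothing else changes.

## Route

Step 1
Reactants: 1 4-methoxy-2-methylphenol; 2 2-chloropropanoic acid (racemic)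
Product: 3 2-(4-methoxy-2-methylphenoxy)propanoic acid (racemic)
Conditions: NaOH, H2O, reflux; then HCl
Reagents that add atoms: none
Why: Williamson ether synthesis: the phenoxide displaces chloride from sodium 2-chloropropanoate in water, the standard entry to 2-aryloxypropanoic acids. The product is racemic, which does not matter because this carbon becomes planar in step 5.

Step 2
Reactants: 3 2-(4-methoxy-2-methylphenoxy)propanoic acid (racemic)
Product: 5 5-methoxy-2,7-dimethylbenzofuran-3(2H)-one (racemic), via 2-(4-methoxy-2-methylphenoxy)propanoyl chloride 4 (not isolated)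
Conditions: (COCl)2, DMF (cat.), CH2Cl2, 23 °C; then AlCl3, CH2Cl2, 0 °C
Reagents that add atoms: none
Why: Intramolecular Friedel–Crafts acylation: acid chloride 4 closes onto the only free position ortho to the ether oxygen, the other being blocked by the methyl group. This is the usual way to benzofuran-3(2H)-ones from aryloxy acids.

Step 3
Reactants: 5 5-methoxy-2,7-dimethylbenzofuran-3(2H)-one (racemic)
Product: 6 5-hydroxy-2,7-dimethylbenzofuran-3(2H)-one (racemic)
Conditions: BBr3, CH2Cl2, −78 → 0 °C
Reagents that add atoms: none
Why: Boron-mediated cleavage of an aryl methyl ether by bromide attack at the O-methyl carbon. The methyl ether directed step 2 but could not be removed late, so it is exchanged here where nothing sensitive is present.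

Step 4
Reactants: 6 5-hydroxy-2,7-dimethylbenzofuran-3(2H)-one (racemic)
Product: 7 2,7-dimethyl-5-(triisopropylsilyloxy)benzofuran-3(2H)-one (racemic)
Conditions: i-Pr3SiCl, imidazole, DMF, 23 °C
Reagents that add atoms: triisopropylsilyl chloride, CC(C)[Si](Cl)(C(C)C)C(C)C
Why: Silylation of the phenol. The triisopropylsilyl aryl ether withstands the amide bases, BF3·OEt2, hydride and palladium chemistry ahead and leaves with fluoride at the end.

Step 5
Reactants: 7 2,7-dimethyl-5-(triisopropylsilyloxy)benzofuran-3(2H)-one (racemic); 8 allyl chloroformate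
Product: 10 allyl 2,7-dimethyl-5-(triisopropylsilyloxy)benzofuran-3-yl carbonate, via sodium 2,7-dimethyl-5-(triisopropylsilyloxy)benzofuran-3-olate 9 (not isolated)
Conditions: NaN(SiMe3)2, TMEDA, THF, −78 °C; then 8, −78 → 0 °C
Reagents that add atoms: none
Why: Enol carbonate formation: deprotonation gives the aromatic benzofuran-3-olate 9, which the hard chloroformate acylates on oxygen. Any C-acylated allyl β-keto ester would enter step 6 through the same ion pair.

Step 6
Reactants: 10 allyl 2,7-dimethyl-5-(triisopropylsilyloxy)benzofuran-3-yl carbonate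
Product: 11 (S)-2-allyl-2,7-dimethyl-5-(triisopropylsilyloxy)benzofuran-3(2H)-one
Conditions: Pd2(dba)3·CHCl3 (2.5 mol %), (S,S)-ANDEN-phenyl Trost ligand (5.5 mol %), 1,4-dioxane, 23 °C
Reagents that add atoms: none
Why: Decarboxylative asymmetric allylic alkylation (Tsuji–Trost type): zerovalent palladium ionises the allyl carbonate and loss of CO2 leaves a benzofuran-3-olate/π-allylpalladium ion pair. The C–C bond forms at C2 inside the chiral pocket of the ligand, which selects the enolate face and sets the S quaternary centre. The enolate is generated only at C2, so regiochemistry is fixed.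

Step 7
Reactants: 11 (S)-2-allyl-2,7-dimethyl-5-(triisopropylsilyloxy)benzofuran-3(2H)-one; 12 trimethylsilyldiazomethane
Product: 14 (S)-2-allyl-2,8-dimethyl-6-(triisopropylsilyloxy)chroman-3-one, via (2S)-2-allyl-2,8-dimethyl-6-(triisopropylsilyloxy)-4-(trimethylsilyl)chroman-3-one 13 (not isolated)
Conditions: 12 (2 M in hexanes), BF3·OEt2, CH2Cl2, −78 → −20 °C; then 1 M HCl, THF, 23 °C
Reagents that add atoms: none
Why: BF3 activates the C3 carbonyl of 11, the nucleophilic carbon of 12 adds to it, and the β-boryloxy diazonium ion loses N2 with a 1,2-shift, a Tiffeneau–Demjanov-type homologation. The closest known reaction type is the Lewis-acid-promoted trimethylsilyldiazomethane ring expansion of 1-indanones to 2-tetralones and of 1-tetralones to benzosuberones, in which the aryl carbon migrates. Ring B is closed by ring enlargement and not by cyclisation: the aryl carbon C3a of the furanone (C4a of the chroman) moves from C3 to the diazo carbon, which becomes C4, so C3–C4 and C4–C4a are formed and the five-membered ring becomes six-membered. The step needs aryl migration over C2 migration; the aryl carbon is ortho to the ring oxygen and electron-rich, whereas C2 is quaternary, crowded and bears the inductively withdrawing O1. It also needs migration over closure to the spiro-epoxide, which boron coordination of the alkoxide and the low temperature favour. A single insertion is secured by the C4 silyl group of 13, which shields the new ketone until acid removes it. No stereocentre is created, since C4 of 13 is stereogenic only until protodesilylation, and C2 has no α-hydrogen and keeps all its bonds, so its S configuration passes unchanged into 14. The allyl group and the aryl silyl ether are inert to the diazoalkane and to BF3·OEt2 at these temperatures.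

Step 8
Reactants: 14 (S)-2-allyl-2,8-dimethyl-6-(triisopropylsilyloxy)chroman-3-one
Product: 16 (S)-2-allyl-2,8-dimethyl-6-(triisopropylsilyloxy)-2H-chromen-3-yl trifluoromethanesulfonate, via potassium (S)-2-allyl-2,8-dimethyl-6-(triisopropylsilyloxy)-2H-chromen-3-olate 15 (not isolated)
Conditions: KN(SiMe3)2, THF, −78 °C; then PhNTf2, −78 → 0 °C
Reagents that add atoms: N-phenylbis(trifluoromethanesulfonimide), O=S(=O)(N(c1ccccc1)S(=O)(=O)C(F)(F)F)C(F)(F)F
Why: Enol triflate formation: C4 carries the only α-hydrogens of 14, so deprotonation gives a single styrene-conjugated enolate 15, which is triflated on oxygen. C2 is quaternary and cannot epimerise.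

Step 9
Reactants: 16 (S)-2-allyl-2,8-dimethyl-6-(triisopropylsilyloxy)-2H-chromen-3-yl trifluoromethanesulfonate
Product: 17 (S)-2-allyl-2,8-dimethyl-6-(triisopropylsilyloxy)-2H-chromene
Conditions: Pd(OAc)2 (5 mol %), PPh3 (10 mol %), HCO2H, Et3N, DMF, 60 °C
Reagents that add atoms: none
Why: Palladium-catalysed formate reduction of an enol triflate: zerovalent palladium inserts into the C3–O bond, formate replaces triflate, and loss of CO2 followed by C–H reductive elimination leaves the C3=C4 alkene. Insertion of the alkenylpalladium into the neighbouring allyl group would need a four-membered ring and should not compete.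

Step 10
Reactants: 17 (S)-2-allyl-2,8-dimethyl-6-(triisopropylsilyloxy)-2H-chromene
Product: 19 3-[(S)-2,8-dimethyl-6-(triisopropylsilyloxy)-2H-chromen-2-yl]propan-1-ol, via 9-{3-[(S)-2,8-dimethyl-6-(triisopropylsilyloxy)-2H-chromen-2-yl]propyl}-9-borabicyclo[3.3.1]nonane 18 (not isolated)
Conditions: 9-BBN, THF, 0 → 23 °C; then NaBO3·4H2O, H2O, 23 °C
Reagents that add atoms: sodium perborate, [Na+].[Na+].O[B-]1(O)OO[B-](O)(O)OO1
Why: Hydroboration–oxidation: 9-BBN adds anti-Markovnikov to the monosubstituted alkene much faster than to the cis-disubstituted styrenic C3=C4 bond next to the quaternary C2. The mild perborate oxidation spares the aryl silyl ether.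

Step 11
Reactants: 19 3-[(S)-2,8-dimethyl-6-(triisopropylsilyloxy)-2H-chromen-2-yl]propan-1-ol; 20 ethyl 2-(triphenylphosphoranylidene)propanoate
Product: 22 ethyl (E)-5-[(S)-2,8-dimethyl-6-(triisopropylsilyloxy)-2H-chromen-2-yl]-2-methylpent-2-enoate, via 3-[(S)-2,8-dimethyl-6-(triisopropylsilyloxy)-2H-chromen-2-yl]propanal 21 (not isolated)
Conditions: Dess–Martin periodinane, CH2Cl2, 0 → 23 °C; then 20, 23 °C
Reagents that add atoms: none
Why: Dess–Martin oxidation gives aldehyde 21, which is trapped in the same flask by the stabilised ylide 20 in a Wittig reaction. α-Methyl stabilised ylides give the E-trisubstituted enoate, and the one-pot mode avoids handling the aldehyde.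

Step 12
Reactants: 22 ethyl (E)-5-[(S)-2,8-dimethyl-6-(triisopropylsilyloxy)-2H-chromen-2-yl]-2-methylpent-2-enoate
Product: 23 (E)-5-[(S)-2,8-dimethyl-6-(triisopropylsilyloxy)-2H-chromen-2-yl]-2-methylpent-2-en-1-ol
Conditions: i-Bu2AlH, CH2Cl2, −78 °C; then aq. sodium potassium tartrate
Reagents that add atoms: none
Why: 1,2-Reduction of the enoate to the allylic alcohol by the aluminium hydride at low temperature. The alkene geometry, the chromene and the silyl ether are untouched.

Step 13
Reactants: 23 (E)-5-[(S)-2,8-dimethyl-6-(triisopropylsilyloxy)-2H-chromen-2-yl]-2-methylpent-2-en-1-ol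
Product: 24 (S)-2-[(E)-5-bromo-4-methylpent-3-en-1-yl]-2,8-dimethyl-6-(triisopropylsilyloxy)-2H-chromene
Conditions: CBr4, PPh3, CH2Cl2, 0 °C
Reagents that add atoms: tetrabromomethane, BrC(Br)(Br)Br
Why: Appel bromination: bromide displaces the alkoxyphosphonium group at the primary carbon under neutral conditions, without allylic transposition or E/Z change. The bromide is used directly in step 18.

Step 14
Reactants: 25 geraniol
Product: 26 (2S,3S)-2,3-epoxygeraniol
Conditions: Ti(OiPr)4 (5 mol %), L-(+)-diethyl tartrate (6 mol %), t-BuOOH, 4 Å molecular sieves, CH2Cl2, −20 °C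
Reagents that add atoms: tert-butyl hydroperoxide, CC(C)(C)OO
Why: Sharpless asymmetric epoxidation: the titanium tartrate complex binds the allylic alcohol and delivers oxygen to one face of the C2=C3 alkene, L-(+)-tartrate giving the 2S,3S epoxide. The remote trisubstituted alkene is not an allylic alcohol and is left alone. This sets the future C8' stereocentre.

Step 15
Reactants: 26 (2S,3S)-2,3-epoxygeraniol
Product: 27 (2R,3S)-1-chloro-2,3-epoxy-3,7-dimethyloct-6-ene
Conditions: PPh3, CCl4, NaHCO3, reflux
Reagents that add atoms: tetrachloromethane, ClC(Cl)(Cl)Cl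
Why: Appel-type chlorination of the primary alcohol under neutral, bicarbonate-buffered conditions leaves the acid-sensitive trisubstituted epoxide intact. The descriptor at C2 changes only because chlorine raises the priority of C1.

Step 16
Reactants: 27 (2R,3S)-1-chloro-2,3-epoxy-3,7-dimethyloct-6-ene
Product: 28 (S)-3,7-dimethyloct-6-en-1-yn-3-ol
Conditions: n-BuLi (3.2 equiv), THF, −78 → −30 °C; then aq. NH4Cl
Reagents that add atoms: none
Why: Base-induced fragmentation of a 2,3-epoxy chloride to a propargylic alcohol: lithiation at the chloromethyl carbon, β-elimination that opens the epoxide at C2–O, and dehydrochlorination to the acetylide. The C3–O bond is never broken, so the carbinol keeps its configuration.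

Step 17
Reactants: 28 (S)-3,7-dimethyloct-6-en-1-yn-3-ol
Product: 29 (S,E)-3,7-dimethyl-1-(tributylstannyl)octa-1,6-dien-3-ol
Conditions: Bu3SnH, PdCl2(PPh3)2 (2 mol %), THF, 0 → 23 °C
Reagents that add atoms: tributyltin hydride, CCCC[SnH](CCCC)CCCC
Why: Palladium-catalysed syn-hydrostannation of a terminal alkyne: the bulky tertiary carbinol directs tin to the terminal carbon and gives the E-vinylstannane. The free hydroxyl is tolerated.

Step 18
Reactants: 24 (S)-2-[(E)-5-bromo-4-methylpent-3-en-1-yl]-2,8-dimethyl-6-(triisopropylsilyloxy)-2H-chromene; 29 (S,E)-3,7-dimethyl-1-(tributylstannyl)octa-1,6-dien-3-ol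
Product: 30 (S)-2-[(3E,6E,8S)-8-hydroxy-4,8,12-trimethyltrideca-3,6,11-trien-1-yl]-2,8-dimethyl-6-(triisopropylsilyloxy)-2H-chromene
Conditions: Pd2(dba)3 (2.5 mol %), AsPh3 (10 mol %), THF, 40 °C
Reagents that add atoms: none
Why: Stille coupling of an allylic bromide with a vinylstannane: oxidative addition gives a π-allylpalladium species, and transmetalation and reductive elimination join C5' to C6' at the less hindered primary terminus with retention of both alkene geometries. The weakly donating arsine speeds transmetalation, and no base is present.

Step 19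
Reactants: 30 (S)-2-[(3E,6E,8S)-8-hydroxy-4,8,12-trimethyltrideca-3,6,11-trien-1-yl]-2,8-dimethyl-6-(triisopropylsilyloxy)-2H-chromene
Product: 31 (S)-2-[(3E,6E,8S)-8-hydroxy-4,8,12-trimethyltrideca-3,6,11-trien-1-yl]-2,8-dimethyl-2H-chromen-6-ol
Conditions: Bu4NF, AcOH, THF, 0 °C
Reagents that add atoms: none
Why: Fluoride cleaves the aryl O–Si bond. Buffering with acetic acid keeps the chromenol from standing as its air-sensitive phenoxide and spares the tertiary allylic alcohol.

## Compound list

1 | 4-methoxy-2-methylphenol | COc1ccc(O)c(C)c1 | starting material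
2 | 2-chloropropanoic acid (racemic) | CC(Cl)C(=O)O | starting material
3 | 2-(4-methoxy-2-methylphenoxy)propanoic acid (racemic) | CC(Oc1ccc(OC)cc1C)C(=O)O | intermediate
4 | 2-(4-methoxy-2-methylphenoxy)propanoyl chloride (racemic) | CC(Oc1ccc(OC)cc1C)C(Cl)=O | intermediate
5 | 5-methoxy-2,7-dimethylbenzofuran-3(2H)-one (racemic) | CC1Oc2c(C)cc(OC)cc2C1=O | intermediate
6 | 5-hydroxy-2,7-dimethylbenzofuran-3(2H)-one (racemic) | CC1Oc2c(C)cc(O)cc2C1=O | intermediate
7 | 2,7-dimethyl-5-(triisopropylsilyloxy)benzofuran-3(2H)-one (racemic) | CC1Oc2c(C)cc(O[Si](C(C)C)(C(C)C)C(C)C)cc2C1=O | intermediate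
8 | allyl chloroformate | C=CCOC(=O)Cl | starting material
9 | sodium 2,7-dimethyl-5-(triisopropylsilyloxy)benzofuran-3-olate | [Na+].[O-]c1c(C)oc2c(C)cc(O[Si](C(C)C)(C(C)C)C(C)C)cc12 | intermediate
10 | allyl 2,7-dimethyl-5-(triisopropylsilyloxy)benzofuran-3-yl carbonate | C=CCOC(=O)Oc1c(C)oc2c(C)cc(O[Si](C(C)C)(C(C)C)C(C)C)cc12 | intermediate
11 | (S)-2-allyl-2,7-dimethyl-5-(triisopropylsilyloxy)benzofuran-3(2H)-one | C=CC[C@@]1(C)C(=O)c2cc(O[Si](C(C)C)(C(C)C)C(C)C)cc(C)c2O1 | intermediate
12 | trimethylsilyldiazomethane | C[Si](C)(C)C=[N+]=[N-] | starting material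
13 | (2S)-2-allyl-2,8-dimethyl-6-(triisopropylsilyloxy)-4-(trimethylsilyl)chroman-3-one (C4 epimers) | C=CC[C@@]1(C)C(=O)C([Si](C)(C)C)c2cc(O[Si](C(C)C)(C(C)C)C(C)C)cc(C)c2O1 | intermediate
14 | (S)-2-allyl-2,8-dimethyl-6-(triisopropylsilyloxy)chroman-3-one | C=CC[C@@]1(C)C(=O)Cc2cc(O[Si](C(C)C)(C(C)C)C(C)C)cc(C)c2O1 | intermediate
15 | potassium (S)-2-allyl-2,8-dimethyl-6-(triisopropylsilyloxy)-2H-chromen-3-olate | [K+].C=CC[C@@]1(C)C([O-])=Cc2cc(O[Si](C(C)C)(C(C)C)C(C)C)cc(C)c2O1 | intermediate
16 | (S)-2-allyl-2,8-dimethyl-6-(triisopropylsilyloxy)-2H-chromen-3-yl trifluoromethanesulfonate | C=CC[C@@]1(C)C(OS(=O)(=O)C(F)(F)F)=Cc2cc(O[Si](C(C)C)(C(C)C)C(C)C)cc(C)c2O1 | intermediate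
17 | (S)-2-allyl-2,8-dimethyl-6-(triisopropylsilyloxy)-2H-chromene | C=CC[C@@]1(C)C=Cc2cc(O[Si](C(C)C)(C(C)C)C(C)C)cc(C)c2O1 | intermediate
18 | 9-{3-[(S)-2,8-dimethyl-6-(triisopropylsilyloxy)-2H-chromen-2-yl]propyl}-9-borabicyclo[3.3.1]nonane | C(CC[C@@]1(C)C=Cc2cc(O[Si](C(C)C)(C(C)C)C(C)C)cc(C)c2O1)B3C4CCCC3CCC4 | intermediate
19 | 3-[(S)-2,8-dimethyl-6-(triisopropylsilyloxy)-2H-chromen-2-yl]propan-1-ol | OCCC[C@@]1(C)C=Cc2cc(O[Si](C(C)C)(C(C)C)C(C)C)cc(C)c2O1 | intermediate
20 | ethyl 2-(triphenylphosphoranylidene)propanoate | CCOC(=O)C(C)=P(c1ccccc1)(c1ccccc1)c1ccccc1 | starting material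
21 | 3-[(S)-2,8-dimethyl-6-(triisopropylsilyloxy)-2H-chromen-2-yl]propanal | O=CCC[C@@]1(C)C=Cc2cc(O[Si](C(C)C)(C(C)C)C(C)C)cc(C)c2O1 | intermediate
22 | ethyl (E)-5-[(S)-2,8-dimethyl-6-(triisopropylsilyloxy)-2H-chromen-2-yl]-2-methylpent-2-enoate | CCOC(=O)/C(C)=C/CC[C@@]1(C)C=Cc2cc(O[Si](C(C)C)(C(C)C)C(C)C)cc(C)c2O1 | intermediate
23 | (E)-5-[(S)-2,8-dimethyl-6-(triisopropylsilyloxy)-2H-chromen-2-yl]-2-methylpent-2-en-1-ol | OC/C(C)=C/CC[C@@]1(C)C=Cc2cc(O[Si](C(C)C)(C(C)C)C(C)C)cc(C)c2O1 | intermediate
24 | (S)-2-[(E)-5-bromo-4-methylpent-3-en-1-yl]-2,8-dimethyl-6-(triisopropylsilyloxy)-2H-chromene | BrC/C(C)=C/CC[C@@]1(C)C=Cc2cc(O[Si](C(C)C)(C(C)C)C(C)C)cc(C)c2O1 | intermediate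
25 | geraniol | CC(C)=CCC/C(C)=C/CO | starting material
26 | (2S,3S)-2,3-epoxygeraniol, that is [(2S,3S)-3-methyl-3-(4-methylpent-3-en-1-yl)oxiran-2-yl]methanol | OC[C@@H]1O[C@@]1(C)CCC=C(C)C | intermediate
27 | (2R,3S)-1-chloro-2,3-epoxy-3,7-dimethyloct-6-ene | ClC[C@@H]1O[C@@]1(C)CCC=C(C)C | intermediate
28 | (S)-3,7-dimethyloct-6-en-1-yn-3-ol | CC(C)=CCC[C@](C)(O)C#C | intermediate
29 | (S,E)-3,7-dimethyl-1-(tributylstannyl)octa-1,6-dien-3-ol | CC(C)=CCC[C@](C)(O)/C=C/[Sn](CCCC)(CCCC)CCCC | intermediate
30 | (S)-2-[(3E,6E,8S)-8-hydroxy-4,8,12-trimethyltrideca-3,6,11-trien-1-yl]-2,8-dimethyl-6-(triisopropylsilyloxy)-2H-chromene | CC(C)=CCC[C@](C)(O)/C=C/C/C(C)=C/CC[C@@]1(C)C=Cc2cc(O[Si](C(C)C)(C(C)C)C(C)C)cc(C)c2O1 | intermediate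
31 | (S)-2-[(3E,6E,8S)-8-hydroxy-4,8,12-trimethyltrideca-3,6,11-trien-1-yl]-2,8-dimethyl-2H-chromen-6-ol | CC(C)=CCC[C@](C)(O)/C=C/C/C(C)=C/CC[C@@]1(C)C=Cc2cc(O)cc(C)c2O1 | target

## Step count and risks

Total step count: 19. Longest linear sequence: 15 steps (steps 1 to 13, then 18 and 19). Steps 14 to 17 prepare the stannane fragment 29 from geraniol.

**Step 7 (key step).** The diazoalkane may fail to add to the C3 carbonyl, which is flanked by a quaternary carbon and deactivated as a vinylogous ester through O1. The betaine may also close on oxygen to a spiro-epoxide, or C2 may shift in place of the aryl carbon. The fallback sets out from 11 and returns at 14. Ketone 11 is methylenated with Ph3P=CH2 (from Ph3PCH3Br and KOt-Bu, toluene, 90 °C) to (S)-2-allyl-2,7-dimethyl-3-methylidene-5-(triisopropylsilyloxy)-2,3-dihydrobenzofuran F1, which cannot aromatise because C2 is quaternary. Treatment of this electron-rich exocyclic styrene with PhI(OH)OTs in 95% methanol effects the known iodine-mediated oxidative rearrangement of 1-methylidene benzocycloalkanes. Methanol adds at C3, the aryl group shifts to the former methylidene carbon with loss of iodobenzene, and work-up gives 14. The same two bonds are formed, but through alkene oxidation instead of carbonyl addition.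

**Step 6.** The flat, aromatic enolate may be discriminated poorly in its outer-sphere attack on the π-allyl complex, and O-allylation may compete. The fallback sets out from 7 and returns at 11. Ketone 7 is allylated directly with allyl bromide under asymmetric phase-transfer catalysis (a cinchona-derived N-arylmethyl quaternary ammonium salt, 50% aqueous KOH, toluene, 0 °C). This is the chiral ion-pair alkylation known for 2-substituted 1-indanones and 1-tetralones. It makes no compound outside the list (entry F0) and bypasses 10.

**Step 9.** The palladium hydride formed from formate may isomerise the terminal allyl alkene into conjugation, or oxidative addition to the hindered triflate may be slow. The fallback sets out from 14 and returns at 17. Ketone 14 is reduced with NaBH4 (MeOH, 0 °C) to (2S)-2-allyl-2,8-dimethyl-6-(triisopropylsilyloxy)chroman-3-ol F2, a mixture of C3 epimers. F2 is dehydrated with Burgess reagent (toluene, 70 °C) by syn-elimination of the sulfamate with a benzylic C4 hydrogen. C2 has no hydrogen, so only the C3=C4 alkene can form.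

**Step 18.** The 2-methyl-substituted π-allylpalladium intermediate may equilibrate by σ–π–σ isomerisation, with loss of the C3'=C4' geometry or coupling at the branched terminus, and the stannane may protodestannylate. The fallback sets out from 24 and 28 and returns at 30. The terminal alkyne 28 is coupled with bromide 24 under copper mediation (CuI, NaI, K2CO3, DMF, 23 °C) to (S)-2-[(3E,8S)-8-hydroxy-4,8,12-trimethyltrideca-3,11-dien-6-yn-1-yl]-2,8-dimethyl-6-(triisopropylsilyloxy)-2H-chromene F3. The propargylic alkoxide of F3 then directs trans-hydroalumination with NaAlH2(OCH2CH2OCH3)2 (THF, 0 → 23 °C), and protonation gives the E-alkene of 30.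

**Step 17.** Tin may add at the internal alkyne carbon, and the product may lose tin on silica. The fallback sets out from 28 and returns at 30. Alkyne 28 is hydroborated with pinacolborane (Cp2ZrHCl as catalyst, CH2Cl2, 23 °C). The hydroxyl consumes one further equivalent as a borate that is hydrolysed on work-up, leaving (S,E)-3,7-dimethyl-1-(4,4,5,5-tetramethyl-1,3,2-dioxaborolan-2-yl)octa-1,6-dien-3-ol F4. F4 is joined to bromide 24 by Suzuki–Miyaura coupling (Pd(PPh3)4, aqueous K3PO4, THF, 50 °C), which replaces tin by boron in the fragment union.

## Further compounds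

F1 | step 7 | (S)-2-allyl-2,7-dimethyl-3-methylidene-5-(triisopropylsilyloxy)-2,3-dihydrobenzofuran | C=CC[C@@]1(C)C(=C)c2cc(O[Si](C(C)C)(C(C)C)C(C)C)cc(C)c2O1
F0 | step 6 | none | none
F2 | step 9 | (2S)-2-allyl-2,8-dimethyl-6-(triisopropylsilyloxy)chroman-3-ol | C=CC[C@@]1(C)C(O)Cc2cc(O[Si](C(C)C)(C(C)C)C(C)C)cc(C)c2O1
F3 | step 18 | (S)-2-[(3E,8S)-8-hydroxy-4,8,12-trimethyltrideca-3,11-dien-6-yn-1-yl]-2,8-dimethyl-6-(triisopropylsilyloxy)-2H-chromene | CC(C)=CCC[C@](C)(O)C#CC/C(C)=C/CC[C@@]1(C)C=Cc2cc(O[Si](C(C)C)(C(C)C)C(C)C)cc(C)c2O1
F4 | step 17 | (S,E)-3,7-dimethyl-1-(4,4,5,5-tetramethyl-1,3,2-dioxaborolan-2-yl)octa-1,6-dien-3-ol | CC(C)=CCC[C@](C)(O)/C=C/B1OC(C)(C)C(C)(C)O1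
A1 | alternative 1 | (3Z,5S)-5,9-dimethyl-5-(prop-1-yn-1-yloxy)deca-3,8-dien-1-yne | CC(C)=CCC[C@@](OC#CC)(C)/C=C\C#C
A2 | alternative 1 | ethynylboronic acid pinacol ester | C#CB1OC(C)(C)C(C)(C)O1
A3 | alternative 1 | (S)-2,8-dimethyl-2-(4-methylpent-3-en-1-yl)-6-(pinacolboryl)-2H-chromene | CC(C)=CCC[C@@]1(C)C=Cc2cc(B3OC(C)(C)C(C)(C)O3)cc(C)c2O1
A4 | alternative 2 | ethyl (2E,6S)-2,6-dimethyl-6-[2-methyl-4-(pivaloyloxy)phenoxy]oct-2-en-7-ynoate | CCOC(=O)/C(C)=C/CC[C@@](C)(C#C)Oc1ccc(OC(=O)C(C)(C)C)cc1C
A5 | alternative 2 | ethyl (S,E)-5-[2,8-dimethyl-6-(pivaloyloxy)-2H-chromen-2-yl]-2-methylpent-2-enoate | CCOC(=O)/C(C)=C/CC[C@@]1(C)C=Cc2cc(OC(=O)C(C)(C)C)cc(C)c2O1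
A6 | alternative 3 | 5-(tert-butyldimethylsilyloxy)-2-hydroxy-3-methylbenzaldehyde | O=Cc1cc(O[Si](C)(C)C(C)(C)C)cc(C)c1O
A7 | alternative 3 | (2E,6E,9E,11S)-11-hydroxy-3,7,11,15-tetramethylhexadeca-2,6,9,14-tetraenal | O=C/C=C(C)/CC/C=C(C)/C/C=C/[C@@](C)(O)CCC=C(C)C
A8 | alternative 3 | (S)-6-(tert-butyldimethylsilyloxy)-2-[(3E,6E,8S)-8-hydroxy-4,8,12-trimethyltrideca-3,6,11-trien-1-yl]-2,8-dimethyl-2H-chromene-3-carbaldehyde | CC(C)=CCC[C@](C)(O)/C=C/C/C(C)=C/CC[C@@]1(C)C(C=O)=Cc2cc(O[Si](C)(C)C(C)(C)C)cc(C)c2O1
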